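In the 2.5 min a flask runs at fixed temperature, what you want to know is how the L it spends divides between L.G and L2.

| flask | L | G | time | remark |
|---|---|---|---|---|
| eta | 0.40 M (in portions, 2, over 30 s) | 0.420 M | 2.5 min | first portion at the start, last at 30 s |
| delta | 0.40 M | 0.420 M | 2.5 min | everything together at the start |
| epsilon | 0.40 M (fed, over 30 s) | 0.420 M | 2.5 min | all else is in the flask from the start; the feed brings no volume worth counting |
| theta | 0.40 M | 0.420 M (fed, over 30 s) | 2.5 min | all else is in the flask from the start; the feed brings no volume worth counting |

- the flask with the highest amount of L2, in percent of the L charged ("all alike" if they lie within 1.5 percentage points) (eta / delta / epsilon / theta / all alike)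
- final L2, as a percentage of the L charged, in eta
- final L2, as a percentage of the L charged, in delta
- final L2, as a percentage of the L charged, in epsilon
- final L2, as a percentage of the L charged, in theta

- percent here means L units held: one L.L.G or L2 counts as two
- for a step with 2 of a species take k times the square, and two of it per event
- run time (eta): 2.5 min

L goes to L.G at 0.087 /M^1.5/s times the square of L times the square root of G, and two L go to L2 at twice 0.015 /M/s times the square of L. The square of L cancels in the ratio, so at a given G how L enters does not move it. With G at its charge, this ratio of L into L2 to L into L.G, the split 0.532 (a selectivity factor), sends 34.7% of that L to L2, before the step from L and L.G takes its part.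

So I expect eta, delta and epsilon to lie together. In theta, at mid-feed, half the charge of G has been fed, and if I take that as the G present, the split rises to 0.752, more than before, and the share to 42.9%. Taking this mid-feed rise in share as a rough measure for the whole run, I commit to theta on top, with L2 about 1.24 times delta's.

The forecast says theta, with 25.3% in eta, 25.6% in delta, 25.2% in epsilon and 32% in theta: “Feeding G starves the sqrt(G) step early while L is at its highest”.

The flasks give theta as the highest, with 25.3% in eta, 25.9% in delta, 25.5% in epsilon and 32.2% in theta.

    L + G → L.G, rate k1*[L]^2*[G]^0.5 (k1 = 0.087 /M^1.5/s)
    2 L → L2 (k2 = 0.015 /M/s)
    L + L.G → L.L.G (k3 = 0.050 /M/s)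

Theta ends at 1.24 times delta's L2. Over the first 30 s, G averages 0.169 M in theta against 0.403 M in epsilon. For theta's neighbour charged with 0.17 M of G, the same mid-feed reckoning, at half that charge, gives a split of 1.18 and a share of 54.2%, which is 1.26 times theta's mid-feed share. That neighbour's L2 ends at 39.8% of the L charged, 1.24 times theta's.

(The numbers of this flask were drawn at random within sensible limits, and the outcome is calculated.)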